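**Plan**

Numbering of the target: lactone O1–C2(=O)–C3(=CH2)–C3a–C8a; cycloheptane C3a–C4H2–C5(OH)–C6(CH3)–C7(OH)(acyl)–C8(O‑ester)–C8a.
Retrosynthesis cuts, in order: (1) C3a–C8a together with the lactone C2–O1 bond, giving lactol 24 with a (Z)‑2‑(bromomethyl)enoate arm; (2) the C3a–C3 bond (aldehyde + methyl acrylate); (3) the C8 ester; (4) C7–C(acyl) (pyranone ketone + alkyne); (5) C5–C6 and O–C8a of a temporary pyran (diene + aldehyde).
Forward: a hetero‑Diels–Alder reaction builds a pyran (oxygen bridging C5 and C8a) that carries C5–C8; the side chain is put on C7, the ester on C8 and the enoate arm on C4; one indium cascade then opens the lactol and closes first the cycloheptane, then the lactone.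
Stereochemistry: C5/C6 from the catalyst‑controlled endo cycloaddition, C8 from epoxidation anti to the C6 methyl, C7 from axial alkynyl addition, C8a/C3a from the cascade; the side‑chain carbinol comes from (R)‑but‑3‑yn‑2‑ol and the ester centre from (R)‑2‑methylbutanoic acid.
Enabling feature: in the cis‑fused α‑methylene‑γ‑butyrolactone the array O1–C8a–C3a–C3(=CH2)–C2(=O) is what an aldehyde carbon (C8a) and the γ‑carbon (C3a) of a 2‑(alkoxycarbonyl)allyl metal give; C8a–O and C5–OH are 1,5‑related, so a six‑membered lactol can mask the aldehyde and release the free C5–OH on opening.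

Key step: step 14

Assumption: the (1S,2R) ligand enantiomer is taken to deliver the (2R,3S)‑pyranone 7; if the sense of induction is the opposite, the mirror‑image ligand is used and nothing else changes.

**Route**

Step 1
Reactants: 1 (E)-4-methoxybut-3-en-2-one
Product: 3 (E)-1-methoxypent-1-en-3-one, via lithium dienolate 2 (not isolated)
Conditions: LiN(SiMe3)2, THF, −78 °C; then MeI, −78 to −20 °C
Reagents that add atoms: iodomethane, CI
Why: kinetic deprotonation of the vinylogous ester at its only enolisable position (the acetyl methyl) and C‑methylation of the dienolate is a standard enolate alkylation; no stereocentre is formed.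

Step 2
Reactants: 3 (E)-1-methoxypent-1-en-3-one
Product: 4 (1E,3Z)-1-methoxy-3-(trimethylsilyloxy)penta-1,3-diene
Conditions: Me3SiOTf, Et3N, Et2O, 0 °C
Reagents that add atoms: trimethylsilyl trifluoromethanesulfonate, C[Si](C)(C)OS(=O)(=O)C(F)(F)F
Why: soft enolisation and O‑silylation of the ethyl ketone should give the thermodynamically preferred (Z)‑silyl enol ether, i.e. the 4‑methyl‑1‑methoxy‑3‑silyloxy diene.

Step 3
Reactants: 4 (1E,3Z)-1-methoxy-3-(trimethylsilyloxy)penta-1,3-diene; 5 3-[(tert-butyldimethylsilyl)oxy]propanal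
Product: 7 (2R,3S)-2-[2-(tert-butyldimethylsilyloxy)ethyl]-3-methyl-2,3-dihydro-4H-pyran-4-one, via cycloadduct 6 (not isolated)
Conditions: [Cr(L)Cl] (5 mol%; L = dianion C27H29NO2 of the Schiff base from (1S,2R)-1-aminoindan-2-ol and 3-(1-adamantyl)-2-hydroxy-5-methylbenzaldehyde, trivalent chromium), 4 Å molecular sieves, t-BuOMe, rt; then CF3CO2H (cat.), CH2Cl2, 0 °C; aq. NaHCO3
Reagents that add atoms: none
Why: catalytic asymmetric hetero‑Diels–Alder reaction in which the endo [4+2] addition of the (1E,3Z)‑diene places the C2 side chain and the C3 methyl cis, the chiral chromium Lewis acid selects the aldehyde face (C2), and acid then removes Me3Si and MeOH to give the enone.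

Step 4
Reactants: 7 (2R,3S)-2-[2-(tert-butyldimethylsilyloxy)ethyl]-3-methyl-2,3-dihydro-4H-pyran-4-one
Product: 9 (2R,3S,5S,6R)-2-[2-(tert-butyldimethylsilyloxy)ethyl]-5-hydroxy-6-[(4-methoxybenzyl)oxy]-3-methyltetrahydro-4H-pyran-4-one, via epoxide 8 (not isolated)
Conditions: dimethyldioxirane, acetone/CH2Cl2, 0 °C; evaporate; 4-methoxybenzyl alcohol, ZnCl2, THF, −78 to 0 °C
Reagents that add atoms: dimethyldioxirane, CC1(C)OO1; 4-methoxybenzyl alcohol, COc1ccc(CO)cc1
Why: epoxidation of the enol ether C5=C6 should occur on the face opposite the pseudo‑axial C3 methyl, and ZnCl2‑assisted opening at the acetal carbon with inversion (glycal‑epoxide glycosylation type) gives the trans 5‑hydroxy‑6‑alkoxy pattern, both groups equatorial.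

Step 5
Reactants: 10 (R)-but-3-yn-2-ol
Product: 11 (R)-3-(tert-butyldimethylsilyloxy)but-1-yne
Conditions: t-BuMe2SiCl, imidazole, DMF, rt
Reagents that add atoms: tert-butyldimethylsilyl chloride, CC(C)(C)[Si](C)(C)Cl
Why: standard silylation of a secondary alcohol; the stereocentre is not touched.

Step 6
Reactants: 9 (2R,3S,5S,6R)-2-[2-(tert-butyldimethylsilyloxy)ethyl]-5-hydroxy-6-[(4-methoxybenzyl)oxy]-3-methyltetrahydro-4H-pyran-4-one; 11 (R)-3-(tert-butyldimethylsilyloxy)but-1-yne
Product: 13 (2R,3R,4R,5S,6R)-4-[(3R)-3-(tert-butyldimethylsilyloxy)but-1-yn-1-yl]-6-[2-(tert-butyldimethylsilyloxy)ethyl]-2-[(4-methoxybenzyl)oxy]-5-methyltetrahydro-2H-pyran-3,4-diol, via lithium acetylide 12 (not isolated)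
Conditions: 11 (3.3 equiv), n-BuLi (3.1 equiv), THF, −78 °C; then 9, −78 to −30 °C; aq. NH4Cl
Reagents that add atoms: none
Why: alkynyllithium 1,2‑addition to the ketone, in which the slim nucleophile should enter axially, anti to the axial methyl on the neighbouring carbon of the chair (side chain, OH and OPMB equatorial), to give the equatorial tertiary alcohol; the first equivalent only deprotonates the free OH.

Step 7
Reactants: 13 (2R,3R,4R,5S,6R)-4-[(3R)-3-(tert-butyldimethylsilyloxy)but-1-yn-1-yl]-6-[2-(tert-butyldimethylsilyloxy)ethyl]-2-[(4-methoxybenzyl)oxy]-5-methyltetrahydro-2H-pyran-3,4-diol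
Product: 15 (3R)-3-(tert-butyldimethylsilyloxy)-1-[(2R,3R,4S,5S,6R)-6-[2-(tert-butyldimethylsilyloxy)ethyl]-3,4-dihydroxy-2-[(4-methoxybenzyl)oxy]-5-methyltetrahydro-2H-pyran-4-yl]butan-1-one, via alkylidene carbonate 14 (not isolated)
Conditions: AgOAc (10 mol%), DBU (1 equiv), CO2 (1 MPa), MeCN, rt; then H2O, 40 °C
Reagents that add atoms: carbon dioxide, O=C=O (its oxygen becomes the ketone oxygen); water, O (hydrolyses carbonate 14)
Why: silver‑catalysed carboxylative cyclisation of a tertiary propargylic alcohol (5‑exo‑dig attack of the carbonate on the activated alkyne) followed by hydrolysis of the enol carbonate is a formal hydration that can only place the carbonyl on the alkyne carbon next to the carbinol; no stereocentre is touched.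

Step 8
Reactants: 15 (3R)-3-(tert-butyldimethylsilyloxy)-1-[(2R,3R,4S,5S,6R)-6-[2-(tert-butyldimethylsilyloxy)ethyl]-3,4-dihydroxy-2-[(4-methoxybenzyl)oxy]-5-methyltetrahydro-2H-pyran-4-yl]butan-1-one; 16 (R)-2-methylbutanoic acid
Product: 18 pyranyl (2R)-2-methylbutanoate (ester on the ring C3 oxygen), via O-acylisourea 17 (not isolated)
Conditions: EDC·HCl, DMAP, CH2Cl2, 0 °C to rt
Reagents that add atoms: none
Why: Steglich esterification acylates the only secondary hydroxyl, the tertiary α‑ketol OH being too hindered; the acid stereocentre is carried in unchanged.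

Step 9
Reactants: 18 pyranyl (2R)-2-methylbutanoate with two silyl ethers
Product: 19 primary alcohol (2-hydroxyethyl side chain)
Conditions: HF·pyridine, pyridine, THF, 0 °C
Reagents that add atoms: none
Why: buffered HF desilylation removes a primary tert‑butyldimethylsilyl ether much faster than the secondary one.

Step 10
Reactants: 19 primary alcohol
Product: 20 aldehyde (2-oxoethyl side chain)
Conditions: Dess–Martin periodinane, NaHCO3, CH2Cl2, 0 °C to rt
Reagents that add atoms: none
Why: Dess–Martin oxidation of the only oxidisable (primary) alcohol; the tertiary OH is inert and no stereocentre is α to the new aldehyde.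

Step 11
Reactants: 20 aldehyde; 21 methyl acrylate
Product: 22 Morita–Baylis–Hillman alcohol (methyl 2-methylidene-3-hydroxy-4-pyranylbutanoate, carbinol epimers)
Conditions: methyl acrylate (neat, excess), DABCO (0.5 equiv), rt
Reagents that add atoms: none
Why: Morita–Baylis–Hillman reaction of an α‑unbranched aldehyde; the new carbinol centre is lost in the next step, so its configuration does not matter.

Step 12
Reactants: 22 Morita–Baylis–Hillman alcohol
Product: 23 (Z)-2-(bromomethyl)enoate
Conditions: N-bromosuccinimide, Me2S, CH2Cl2, 0 °C to rt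
Reagents that add atoms: N-bromosuccinimide, O=C1CCC(=O)N1Br
Why: activation of the allylic alcohol as an alkoxysulfonium salt and SN2' attack of bromide (allylic transposition) should give the thermodynamically preferred (Z)‑trisubstituted enoate with the primary bromide.

Step 13
Reactants: 23 (Z)-2-(bromomethyl)enoate
Product: 24 lactol (anomer mixture)
Conditions: DDQ, CH2Cl2/pH 7 aqueous buffer, 0 °C to rt
Reagents that add atoms: none
Why: oxidative cleavage of the 4‑methoxybenzyl acetal under neutral conditions leaves the allylic bromide, ester, ketone and silyl ether untouched.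

Step 14
Reactants: 24 lactol
Product: 27 silyl-protected target lactone, via allylindium aldehyde 25 (not isolated), via hydroxy ester 26 (not isolated)
Conditions: In powder (2 equiv), THF/H2O 1:1, rt; then TsOH·H2O (cat.), CH2Cl2, rt
Reagents that add atoms: none
Why: Indium inserts into the allylic C–Br bond and the allylindium adds through its γ‑carbon (C3a) to the aldehyde (C8a) that the lactol releases by ring–chain tautomerism, after which the cis γ‑hydroxy ester closes to the lactone; the closest known reaction type is the intramolecular Barbier cyclisation of ω‑formyl 2‑(bromomethyl)alk‑2‑enoates to carbocycle‑fused α‑methylene lactones, combined with indium allylation of unprotected lactols in water. The cycloheptane closes 7‑exo‑trig at the aldehyde carbon by SE2' attack, and the lactone closes 5‑exo‑trig by acyl substitution at the methyl ester. The cis ring fusion (C8a relative to C3a) should follow from the (Z)‑allylmetal reacting through a closed chair‑like six‑membered transition state, which gives the syn adduct. The sense relative to the existing centres should come from a chair‑like seven‑membered transition state in which the C7 acyl chain, the C6 methyl, C5–OH and the attacking enoate carbon are equatorial, while the carbonyl oxygen is axial, anti to the axial C8 acyloxy group (opposed dipoles) and syn to the axial C7–OH, which can bridge to indium. The step needs aldehyde‑over‑ketone chemoselectivity, which the far more reactive aldehyde and the neopentyl‑like position of the C7 ketone next to a fully substituted carbon should secure, and γ‑regioselectivity, which the primary C–In bond secures.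

Step 15
Reactants: 27 silyl-protected target lactone
Product: 28 target
Conditions: HF·pyridine, THF, 0 °C to rt
Reagents that add atoms: none
Why: acidic fluoride desilylation of the secondary silyl ether is compatible with the α‑methylene lactone, the ester and the β‑hydroxy ketone that it sets free.

**Compound list**

1 | (E)-4-methoxybut-3-en-2-one | CO/C=C/C(C)=O | starting material
2 | lithium (E)-4-methoxybuta-1,3-dien-2-olate | [Li]OC(=C)/C=C/OC | intermediate (not isolated)
3 | (E)-1-methoxypent-1-en-3-one | CO/C=C/C(=O)CC | intermediate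
4 | (1E,3Z)-1-methoxy-3-(trimethylsilyloxy)penta-1,3-diene | C/C=C(O[Si](C)(C)C)/C=C/OC | intermediate
5 | 3-[(tert-butyldimethylsilyl)oxy]propanal | O=CCCO[Si](C)(C)C(C)(C)C | starting material
6 | cycloadduct: (2R,3S)-2-[2-(tert-butyldimethylsilyloxy)ethyl]-6-methoxy-3-methyl-4-(trimethylsilyloxy)-3,6-dihydro-2H-pyran (acetal centre undefined) | COC1C=C(O[Si](C)(C)C)[C@@H](C)[C@H](O1)CCO[Si](C)(C)C(C)(C)C | intermediate (not isolated)
7 | (2R,3S)-2-[2-(tert-butyldimethylsilyloxy)ethyl]-3-methyl-2,3-dihydro-4H-pyran-4-one (2,3-cis) | C1=CC(=O)[C@@H](C)[C@H](O1)CCO[Si](C)(C)C(C)(C)C | intermediate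
8 | 5,6-epoxide of 7 (2,7-dioxabicyclo[4.1.0]heptan-5-one; epoxide oxygen trans to the methyl and the side chain) | [C@@H]12O[C@@H]1C(=O)[C@@H](C)[C@H](O2)CCO[Si](C)(C)C(C)(C)C | intermediate (not isolated)
9 | (2R,3S,5S,6R)-2-[2-(tert-butyldimethylsilyloxy)ethyl]-5-hydroxy-6-[(4-methoxybenzyl)oxy]-3-methyltetrahydro-4H-pyran-4-one | COc1ccc(CO[C@H]2[C@H](O)C(=O)[C@@H](C)[C@H](O2)CCO[Si](C)(C)C(C)(C)C)cc1 | intermediate
10 | (R)-but-3-yn-2-ol | C#C[C@@H](C)O | starting material
11 | (R)-3-(tert-butyldimethylsilyloxy)but-1-yne | C#C[C@@H](C)O[Si](C)(C)C(C)(C)C | intermediate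
12 | lithium acetylide of 11 | [Li]C#C[C@@H](C)O[Si](C)(C)C(C)(C)C | intermediate (not isolated)
13 | (2R,3R,4R,5S,6R)-4-[(3R)-3-(tert-butyldimethylsilyloxy)but-1-yn-1-yl]-6-[2-(tert-butyldimethylsilyloxy)ethyl]-2-[(4-methoxybenzyl)oxy]-5-methyltetrahydro-2H-pyran-3,4-diol | COc1ccc(CO[C@H]2[C@H](O)[C@](O)(C#C[C@@H](C)O[Si](C)(C)C(C)(C)C)[C@@H](C)[C@H](O2)CCO[Si](C)(C)C(C)(C)C)cc1 | intermediate
14 | spiro (Z)-4-alkylidene-1,3-dioxolan-2-one (cyclic enol carbonate of 13 at the tertiary oxygen) | COc1ccc(CO[C@H]2[C@H](O)[C@@]3(OC(=O)O/C3=C\[C@@H](C)O[Si](C)(C)C(C)(C)C)[C@@H](C)[C@H](O2)CCO[Si](C)(C)C(C)(C)C)cc1 | intermediate (not isolated)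
15 | (3R)-3-(tert-butyldimethylsilyloxy)-1-[(2R,3R,4S,5S,6R)-6-[2-(tert-butyldimethylsilyloxy)ethyl]-3,4-dihydroxy-2-[(4-methoxybenzyl)oxy]-5-methyltetrahydro-2H-pyran-4-yl]butan-1-one | COc1ccc(CO[C@H]2[C@H](O)[C@](O)(C(=O)C[C@@H](C)O[Si](C)(C)C(C)(C)C)[C@@H](C)[C@H](O2)CCO[Si](C)(C)C(C)(C)C)cc1 | intermediate
16 | (R)-2-methylbutanoic acid | CC[C@@H](C)C(=O)O | starting material
17 | O-acylisourea of 16 with EDC | CCN=C(NCCCN(C)C)OC(=O)[C@H](C)CC | intermediate (not isolated)
18 | (2R,3R,4S,5S,6R)-4-[(3R)-3-(tert-butyldimethylsilyloxy)butanoyl]-6-[2-(tert-butyldimethylsilyloxy)ethyl]-4-hydroxy-2-[(4-methoxybenzyl)oxy]-5-methyltetrahydro-2H-pyran-3-yl (2R)-2-methylbutanoate | COc1ccc(CO[C@H]2[C@H](OC(=O)[C@H](C)CC)[C@](O)(C(=O)C[C@@H](C)O[Si](C)(C)C(C)(C)C)[C@@H](C)[C@H](O2)CCO[Si](C)(C)C(C)(C)C)cc1 | intermediate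
19 | as 18 with a 6-(2-hydroxyethyl) group (primary alcohol) | COc1ccc(CO[C@H]2[C@H](OC(=O)[C@H](C)CC)[C@](O)(C(=O)C[C@@H](C)O[Si](C)(C)C(C)(C)C)[C@@H](C)[C@H](O2)CCO)cc1 | intermediate
20 | as 18 with a 6-(2-oxoethyl) group (aldehyde) | COc1ccc(CO[C@H]2[C@H](OC(=O)[C@H](C)CC)[C@](O)(C(=O)C[C@@H](C)O[Si](C)(C)C(C)(C)C)[C@@H](C)[C@H](O2)CC=O)cc1 | intermediate
21 | methyl acrylate | C=CC(=O)OC | starting material
22 | Morita–Baylis–Hillman alcohol: as 18 with a 6-[2-hydroxy-3-(methoxycarbonyl)but-3-en-1-yl] group (carbinol epimers) | COc1ccc(CO[C@H]2[C@H](OC(=O)[C@H](C)CC)[C@](O)(C(=O)C[C@@H](C)O[Si](C)(C)C(C)(C)C)[C@@H](C)[C@H](O2)CC(O)C(=C)C(=O)OC)cc1 | intermediate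
23 | allylic bromide: as 18 with a 6-[(2Z)-3-(bromomethyl)-4-methoxy-4-oxobut-2-en-1-yl] group | COc1ccc(CO[C@H]2[C@H](OC(=O)[C@H](C)CC)[C@](O)(C(=O)C[C@@H](C)O[Si](C)(C)C(C)(C)C)[C@@H](C)[C@H](O2)C/C=C(\CBr)C(=O)OC)cc1 | intermediate
24 | lactol: 23 with the 4-methoxybenzyl group replaced by H (2-hydroxytetrahydropyran, anomer mixture) | OC1[C@H](OC(=O)[C@H](C)CC)[C@](O)(C(=O)C[C@@H](C)O[Si](C)(C)C(C)(C)C)[C@@H](C)[C@H](O1)C/C=C(\CBr)C(=O)OC | intermediate
25 | open-chain hydroxy aldehyde tautomer carrying the allylindium unit (drawn as the allylindium dibromide) | O=C[C@H](OC(=O)[C@H](C)CC)[C@](O)(C(=O)C[C@@H](C)O[Si](C)(C)C(C)(C)C)[C@@H](C)[C@H](O)C/C=C(\C[In](Br)Br)C(=O)OC | intermediate (not isolated)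
26 | cycloheptane hydroxy ester (methyl 2-cycloheptylacrylate, seco-lactone of 27; ring configuration as in the target) | C=C(C(=O)OC)[C@@H]1C[C@@H](O)[C@H](C)[C@@](O)(C(=O)C[C@@H](C)O[Si](C)(C)C(C)(C)C)[C@@H](OC(=O)[C@H](C)CC)[C@@H]1O | intermediate (not isolated)
27 | (3aS,5R,6S,7S,8S,8aR)-7-[(3R)-3-(tert-butyldimethylsilyloxy)butanoyl]-5,7-dihydroxy-6-methyl-3-methylidene-2-oxooctahydro-2H-cyclohepta[b]furan-8-yl (2R)-2-methylbutanoate | C=C1C(=O)O[C@@H]2[C@H]1C[C@@H](O)[C@H](C)[C@@](O)(C(=O)C[C@@H](C)O[Si](C)(C)C(C)(C)C)[C@H]2OC(=O)[C@H](C)CC | intermediate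
28 | (3aS,5R,6S,7S,8S,8aR)-5,7-dihydroxy-7-[(3R)-3-hydroxybutanoyl]-6-methyl-3-methylidene-2-oxooctahydro-2H-cyclohepta[b]furan-8-yl (2R)-2-methylbutanoate | C=C1C(=O)O[C@@H]2[C@H]1C[C@@H](O)[C@H](C)[C@@](O)(C(=O)C[C@@H](C)O)[C@H]2OC(=O)[C@H](C)CC | target

**Count and risks**

Total steps: 15. Longest linear sequence: 14 (steps 1–4 and 6–15; step 5 is a one‑step side branch).

Steps most likely to fail:

1. Step 14 (key step). What may go wrong: E/Z equilibration of the allylindium by 1,3‑metal shift before ring closure (loss of the cis ring fusion), attack on the wrong aldehyde face, or competing addition to the C7 ketone. Fallback, setting out from 22 and coming back at 27: the Morita–Baylis–Hillman alcohol 22 is acetylated (Ac2O, pyridine) to the allylic acetate F1. Copper‑catalysed SN2' borylation (bis(pinacolato)diboron, CuCl, KOAc, DMF) gives the 2‑(methoxycarbonyl)allyl pinacolboronate F2, expected mainly with the ring CH2 cis to CH2B. DDQ in wet CH2Cl2 then gives the lactol boronate F3. Warming F3 in toluene (Sc(OTf)3 as optional catalyst) brings about intramolecular allylboration by a configurationally stable, ketone‑inert allylboronate through a closed chair transition state, and acid‑catalysed lactonisation of the resulting borate gives 27.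

2. Step 7. What may go wrong: sluggish carbonate formation at the hindered internal alkyne, or base‑induced β‑elimination of the silyloxy group once the ketone has formed. Fallback, setting out from 9 and coming back at 15: 2‑lithio‑1,3‑dithiane opens (R)‑propylene oxide to (R)-1-(1,3-dithian-2-yl)propan-2-ol F4, which is silylated (t‑BuMe2SiCl, imidazole) to the silyl ether F5. Lithiation of F5 (n‑BuLi, THF, −30 °C) and addition to ketone 9, again from the axial direction, gives the dithiane diol F6. S‑Methylative hydrolysis (MeI, CaCO3, MeCN/H2O) then unveils the ketone of 15.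

3. Step 11. What may go wrong: amine‑induced β‑elimination (retro‑oxa‑Michael opening of the pyran at the carbon β to the aldehyde) and aldol self‑condensation during the slow reaction. Fallback, setting out from 20 and coming back at 22: the [α‑(methoxycarbonyl)vinyl]aluminium reagent made from methyl propiolate with i‑Bu2AlH and N‑methylmorpholine N‑oxide in THF at 0 °C adds to the aldehyde under non‑basic conditions and gives the same alcohol 22; no new compound is made on the way.

**Further compounds**

F1 | step 14 | acetate of 22 (allylic acetate) | COc1ccc(CO[C@H]2[C@H](OC(=O)[C@H](C)CC)[C@](O)(C(=O)C[C@@H](C)O[Si](C)(C)C(C)(C)C)[C@@H](C)[C@H](O2)CC(OC(C)=O)C(=C)C(=O)OC)cc1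
F2 | step 14 | (E)-2-(methoxycarbonyl)allyl pinacolboronate, 4-methoxybenzyl acetal | COc1ccc(CO[C@H]2[C@H](OC(=O)[C@H](C)CC)[C@](O)(C(=O)C[C@@H](C)O[Si](C)(C)C(C)(C)C)[C@@H](C)[C@H](O2)C/C=C(\CB3OC(C)(C)C(C)(C)O3)C(=O)OC)cc1
F3 | step 14 | lactol boronate (anomer mixture) | OC1[C@H](OC(=O)[C@H](C)CC)[C@](O)(C(=O)C[C@@H](C)O[Si](C)(C)C(C)(C)C)[C@@H](C)[C@H](O1)C/C=C(\CB2OC(C)(C)C(C)(C)O2)C(=O)OC
F4 | step 7 | (R)-1-(1,3-dithian-2-yl)propan-2-ol | C[C@@H](O)CC1SCCCS1
F5 | step 7 | (R)-tert-butyl{[1-(1,3-dithian-2-yl)propan-2-yl]oxy}dimethylsilane | C[C@@H](O[Si](C)(C)C(C)(C)C)CC1SCCCS1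
F6 | step 7 | dithiane diol (1,3-dithiane ketal of the ketone of 15) | COc1ccc(CO[C@H]2[C@H](O)[C@](O)(C3(C[C@@H](C)O[Si](C)(C)C(C)(C)C)SCCCS3)[C@@H](C)[C@H](O2)CCO[Si](C)(C)C(C)(C)C)cc1
F0 | step 11 | none | none
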